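## Retrosynthetic overview

1. Last step: the ten-membered ring is closed at C7–C8 by a decarboxylative radical macrocyclization onto a preformed α-(sulfonylmethyl)butenolide. Loss of sulfinate creates the exo-methylene, so the α-methylene lactone, C7 and C8 arise together and the product is the unprotected target.
2. The seco-acid comes from a C3–C4 Nozaki–Hiyama–Kishi union of a south butenolide vinyl iodide with a north β-silyloxy aldehyde, followed by acetylation and one global acidolysis.
3. South fragment: crotonaldehyde plus a propargyl silyl ether (C6 by asymmetric alkynylation), trans-hydroalumination/iodination (4Z), acrylate ester, ring-closing metathesis.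
4. North fragment: vinylglycolic acid plus angelic acid (C8 carries its angelate from the start), cross-metathesis with methacrolein (9E), acetaldehyde Mukaiyama aldol (C1).
5. Ring order: butenolide first (metathesis), carbocycle last (radical).

Assumption: germacrane numbering is used (C6 lactone carbinol, C8 angelate carbon, C3 acetate carbon, C1 free secondary alcohol, C15 the CH2OH on C4); silyl-protected small building blocks are counted by their unprotected skeleton; C8 is carried as an inconsequential epimer mixture (drawn without configuration) until it becomes a planar radical in step 13.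

## Route

Step 1
Reactants: 1 (E)-but-2-enal; 2 tert-butyldimethyl(prop-2-yn-1-yloxy)silane
Product: 4 (4S,5E)-1-(tert-butyldimethylsilyloxy)hept-5-en-2-yn-4-ol, via methylzinc acetylide 3 (not isolated)
Conditions: 2, ZnMe2, (R,R)-ProPhenol (10 mol%), Ph3PO (20 mol%), toluene, 0 °C; then 1, 0 °C
Reagents that add atoms: none
Why: Zinc–ProPhenol catalysed enantioselective alkynylation of an enal, in which alkynylzinc 3 adds to the Re face of the aldehyde inside the chiral dinuclear zinc pocket and sets C6 (4S in 4; ligand enantiomer chosen accordingly and checked by Mosher analysis).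

Step 2
Reactants: 4 (4S,5E)-1-(tert-butyldimethylsilyloxy)hept-5-en-2-yn-4-ol
Product: 6 (2Z,4S,5E)-1-(tert-butyldimethylsilyloxy)-2-iodohepta-2,5-dien-4-ol, via cyclic sodium alkenylalanate 5 (not isolated)
Conditions: NaAlH2(OCH2CH2OCH3)2, THF, 0 °C; then I2, THF, −78 °C
Reagents that add atoms: iodine, II
Why: Hydroxyl-directed trans-hydroalumination of the propargylic alcohol delivers hydride to the proximal alkyne carbon through the five-membered alanate 5, and iodinolysis with retention gives the (Z)-vinyl iodide that fixes the C4=C5 geometry (C6 cis to the future C3).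

Step 3
Reactants: 7 2-(bromomethyl)prop-2-enoic acid
Product: 8 2-(methylsulfonylmethyl)prop-2-enoic acid
Conditions: MeSO2Na, MeOH, 60 °C
Reagents that add atoms: sodium methanesulfinate, CS(=O)[O-].[Na+]
Why: Sulfinate S-alkylation of the allylic bromide (SN2 and SN2' give the same product) installs the group that later leaves as a sulfonyl radical.

Step 4
Reactants: 6 (2Z,4S,5E)-1-(tert-butyldimethylsilyloxy)-2-iodohepta-2,5-dien-4-ol; 8 2-(methylsulfonylmethyl)prop-2-enoic acid
Product: 9 (2Z,4S,5E)-1-(tert-butyldimethylsilyloxy)-2-iodohepta-2,5-dien-4-yl 2-(methylsulfonylmethyl)prop-2-enoate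
Conditions: EDC·HCl, DMAP (10 mol%), CH2Cl2, 0 °C to rt
Reagents that add atoms: none
Why: Steglich-type carbodiimide esterification of the secondary alcohol, which touches no stereocentre.

Step 5
Reactants: 9 (2Z,4S,5E)-1-(tert-butyldimethylsilyloxy)-2-iodohepta-2,5-dien-4-yl 2-(methylsulfonylmethyl)prop-2-enoate
Product: 10 (5S)-5-[(1Z)-3-(tert-butyldimethylsilyloxy)-2-iodoprop-1-enyl]-3-(methylsulfonylmethyl)furan-2(5H)-one
Conditions: second-generation Grubbs catalyst (5 mol%), toluene (5 mmol/L), 80 °C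
Reagents that add atoms: none
Why: Ring-closing metathesis between the propenyl group and the 1,1-disubstituted acrylate forms the butenolide with loss of propene, while the trisubstituted iodoalkene is inert.

Step 6
Reactants: 11 2-hydroxybut-3-enoic acid (racemic)
Product: 12 4-methoxybenzyl 2-hydroxybut-3-enoate (racemic)
Conditions: KHCO3, 4-methoxybenzyl chloride, Bu4NI (cat.), DMF, rt
Reagents that add atoms: 4-methoxybenzyl chloride, COc1ccc(CCl)cc1
Why: Chemoselective carboxylate O-alkylation gives the acid-labile PMB ester and leaves the α-hydroxyl free.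

Step 7
Reactants: 12 4-methoxybenzyl 2-hydroxybut-3-enoate (racemic); 13 (2Z)-2-methylbut-2-enoic acid (angelic acid)
Product: 15 4-methoxybenzyl 2-[(2Z)-2-methylbut-2-enoyloxy]but-3-enoate (racemic), via angelic 2,4,6-trichlorobenzoic anhydride 14 (not isolated)
Conditions: 13, 2,4,6-trichlorobenzoyl chloride, Et3N, toluene, rt; then 12, toluene, 70 °C
Reagents that add atoms: none
Why: Yamaguchi-type mixed-anhydride acylation run without DMAP transfers the angeloyl group to the unhindered alcohol without Z-to-E isomerization.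

Step 8
Reactants: 15 4-methoxybenzyl 2-[(2Z)-2-methylbut-2-enoyloxy]but-3-enoate (racemic); 16 2-methylprop-2-enal
Product: 17 4-methoxybenzyl (3E)-4-methyl-2-[(2Z)-2-methylbut-2-enoyloxy]-5-oxopent-3-enoate (racemic at C2)
Conditions: second-generation Hoveyda–Grubbs catalyst (5 mol%), 16 (6 equiv), CH2Cl2, 40 °C
Reagents that add atoms: none
Why: Olefin cross-metathesis of the terminal alkene with methacrolein gives the thermodynamically favoured (E)-2-methyl enal and so fixes the C9=C10 geometry, while the trisubstituted angelate is inert.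

Step 9
Reactants: 17 4-methoxybenzyl (3E)-4-methyl-2-[(2Z)-2-methylbut-2-enoyloxy]-5-oxopent-3-enoate (racemic at C2); 18 triethyl(vinyloxy)silane
Product: 19 4-methoxybenzyl (3E,5S)-4-methyl-2-[(2Z)-2-methylbut-2-enoyloxy]-7-oxo-5-(triethylsilyloxy)hept-3-enoate (C2 epimers)
Conditions: chiral imidodiphosphorimidate (IDPi) acid catalyst (1 mol%), 18 (1.5 equiv), toluene, −40 °C
Reagents that add atoms: none
Why: Catalytic asymmetric Mukaiyama aldol reaction of an acetaldehyde silyl enol ether under silylium–imidodiphosphorimidate catalysis, in which the confined chiral counter-anion directs Si-face attack on the enal to set C1 (S), the transferred TES group protects the new alcohol and the confinement prevents a second aldolization of the product aldehyde.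

Step 10
Reactants: 10 (5S)-5-[(1Z)-3-(tert-butyldimethylsilyloxy)-2-iodoprop-1-enyl]-3-(methylsulfonylmethyl)furan-2(5H)-one; 19 4-methoxybenzyl (3E,5S)-4-methyl-2-[(2Z)-2-methylbut-2-enoyloxy]-7-oxo-5-(triethylsilyloxy)hept-3-enoate (C2 epimers)
Product: 20 4-methoxybenzyl (3E,5S,7S,8Z)-8-(tert-butyldimethylsilyloxymethyl)-7-hydroxy-4-methyl-2-[(2Z)-2-methylbut-2-enoyloxy]-9-[(2R)-4-(methylsulfonylmethyl)-5-oxo-2,5-dihydrofuran-2-yl]-5-(triethylsilyloxy)nona-3,8-dienoate (C2 epimers)
Conditions: CrCl2 (4 equiv), NiCl2 (2 mol%), Kishi-type chiral oxazoline sulfonamide ligand (4.4 equiv), Et3N (4.4 equiv), 19 (1.3 equiv), THF, rt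
Reagents that add atoms: none
Why: Nozaki–Hiyama–Kishi coupling, in which the alkenylchromium formed from the vinyl iodide adds only to the aldehyde with retention of the 4Z geometry, and the chiral sulfonamide ligand, reinforced by the 1,3-anti polar bias of the β-silyloxy aldehyde, directs Re-face addition to set C3 (S).

Step 11
Reactants: 20 4-methoxybenzyl (3E,5S,7S,8Z)-8-(tert-butyldimethylsilyloxymethyl)-7-hydroxy-4-methyl-2-[(2Z)-2-methylbut-2-enoyloxy]-9-[(2R)-4-(methylsulfonylmethyl)-5-oxo-2,5-dihydrofuran-2-yl]-5-(triethylsilyloxy)nona-3,8-dienoate (C2 epimers)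
Product: 21 4-methoxybenzyl (3E,5S,7S,8Z)-7-acetoxy-8-(tert-butyldimethylsilyloxymethyl)-4-methyl-2-[(2Z)-2-methylbut-2-enoyloxy]-9-[(2R)-4-(methylsulfonylmethyl)-5-oxo-2,5-dihydrofuran-2-yl]-5-(triethylsilyloxy)nona-3,8-dienoate (C2 epimers)
Conditions: Ac2O, pyridine, DMAP (cat.), CH2Cl2, 0 °C
Reagents that add atoms: acetic anhydride, CC(=O)OC(C)=O
Why: Standard acetylation of the only free hydroxyl places the C3 acetate of the target.

Step 12
Reactants: 21 4-methoxybenzyl (3E,5S,7S,8Z)-7-acetoxy-8-(tert-butyldimethylsilyloxymethyl)-4-methyl-2-[(2Z)-2-methylbut-2-enoyloxy]-9-[(2R)-4-(methylsulfonylmethyl)-5-oxo-2,5-dihydrofuran-2-yl]-5-(triethylsilyloxy)nona-3,8-dienoate (C2 epimers)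
Product: 22 (3E,5S,7S,8Z)-7-acetoxy-5-hydroxy-8-(hydroxymethyl)-4-methyl-2-[(2Z)-2-methylbut-2-enoyloxy]-9-[(2R)-4-(methylsulfonylmethyl)-5-oxo-2,5-dihydrofuran-2-yl]nona-3,8-dienoic acid (C2 epimers)
Conditions: TFA/CH2Cl2/H2O (10:30:1), 0 °C to rt
Reagents that add atoms: none
Why: Acidolysis (alkyl–oxygen cleavage of the PMB ester and solvolysis of both silyl ethers) unmasks the carboxylic acid radical precursor and the two free hydroxyls of the target in one operation, without touching acetate, angelate or butenolide.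

Step 13
Reactants: 22 (3E,5S,7S,8Z)-7-acetoxy-5-hydroxy-8-(hydroxymethyl)-4-methyl-2-[(2Z)-2-methylbut-2-enoyloxy]-9-[(2R)-4-(methylsulfonylmethyl)-5-oxo-2,5-dihydrofuran-2-yl]nona-3,8-dienoic acid (C2 epimers)
Product: 25 (1S,3S,6R,7R,8R,4Z,9E)-3-acetoxy-8-angeloyloxy-1,15-dihydroxygermacra-4,9,11(13)-trien-12,6-olide (target CNP0153210.6), via C8 allyl radical 23 (not isolated), via C11 lactonyl radical 24 (not isolated)
Conditions: 4CzIPN [2,4,5,6-tetra(carbazol-9-yl)isophthalonitrile] (2 mol%), K2HPO4 (1.1 equiv), degassed DMF (1 mmol/L), 450 nm LEDs, 10 °C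
Reagents that add atoms: none
Why: Proposed new method: single-electron oxidation of the carboxylate of 22 by the photoexcited catalyst and loss of CO2 give the W-shaped α-acyloxy allyl radical 23, whose oxygen-bearing terminus adds 10-exo to C7 of the butenolide anti to the C6 side chain (staggered C6–C7 torsion, hence the trans-lactone and 7R) with the angelate on the outside of the forming ring (expected 8R, under macrocyclic control), and the α-lactonyl radical 24 then expels methanesulfonyl radical (reduced to sulfinate by the catalyst radical anion) to unveil the exo-methylene, the closest known reactions being photoredox decarboxylative Giese macrocyclization and radical allylation (SH2') with allyl sulfones.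

## Compound list

1 | (E)-but-2-enal | C/C=C/C=O | starting material
2 | tert-butyldimethyl(prop-2-yn-1-yloxy)silane | C#CCO[Si](C)(C)C(C)(C)C | starting material
3 | methyl[3-(tert-butyldimethylsilyloxy)prop-1-ynyl]zinc (methylzinc acetylide) | C[Zn]C#CCO[Si](C)(C)C(C)(C)C | intermediate
4 | (4S,5E)-1-(tert-butyldimethylsilyloxy)hept-5-en-2-yn-4-ol | C/C=C/[C@H](O)C#CCO[Si](C)(C)C(C)(C)C | intermediate
5 | cyclic sodium alkenylalanate of 4 (five-membered O–Al–C=C ring, two 2-methoxyethoxy groups on Al) | C/C=C/[C@@H]1O[Al-](OCCOC)(OCCOC)C(CO[Si](C)(C)C(C)(C)C)=C1.[Na+] | intermediate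
6 | (2Z,4S,5E)-1-(tert-butyldimethylsilyloxy)-2-iodohepta-2,5-dien-4-ol | C/C=C/[C@H](O)/C=C(/CO[Si](C)(C)C(C)(C)C)I | intermediate
7 | 2-(bromomethyl)prop-2-enoic acid | C=C(CBr)C(=O)O | starting material
8 | 2-(methylsulfonylmethyl)prop-2-enoic acid | C=C(CS(C)(=O)=O)C(=O)O | intermediate
9 | (2Z,4S,5E)-1-(tert-butyldimethylsilyloxy)-2-iodohepta-2,5-dien-4-yl 2-(methylsulfonylmethyl)prop-2-enoate | C/C=C/[C@H](OC(=O)C(=C)CS(C)(=O)=O)/C=C(/CO[Si](C)(C)C(C)(C)C)I | intermediate
10 | (5S)-5-[(1Z)-3-(tert-butyldimethylsilyloxy)-2-iodoprop-1-enyl]-3-(methylsulfonylmethyl)furan-2(5H)-one | CS(=O)(=O)CC1=C[C@@H](/C=C(/CO[Si](C)(C)C(C)(C)C)I)OC1=O | intermediate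
11 | 2-hydroxybut-3-enoic acid (racemic) | C=CC(O)C(=O)O | starting material
12 | 4-methoxybenzyl 2-hydroxybut-3-enoate (racemic) | C=CC(O)C(=O)OCc1ccc(OC)cc1 | intermediate
13 | (2Z)-2-methylbut-2-enoic acid (angelic acid) | C/C=C(/C)C(=O)O | starting material
14 | angelic 2,4,6-trichlorobenzoic anhydride | C/C=C(/C)C(=O)OC(=O)c1c(Cl)cc(Cl)cc1Cl | intermediate
15 | 4-methoxybenzyl 2-[(2Z)-2-methylbut-2-enoyloxy]but-3-enoate (racemic) | C=CC(OC(=O)/C(C)=C\C)C(=O)OCc1ccc(OC)cc1 | intermediate
16 | 2-methylprop-2-enal | C=C(C)C=O | starting material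
17 | 4-methoxybenzyl (3E)-4-methyl-2-[(2Z)-2-methylbut-2-enoyloxy]-5-oxopent-3-enoate (racemic at C2) | O=C/C(C)=C/C(OC(=O)/C(C)=C\C)C(=O)OCc1ccc(OC)cc1 | intermediate
18 | triethyl(vinyloxy)silane | C=CO[Si](CC)(CC)CC | starting material
19 | 4-methoxybenzyl (3E,5S)-4-methyl-2-[(2Z)-2-methylbut-2-enoyloxy]-7-oxo-5-(triethylsilyloxy)hept-3-enoate (C2 epimers) | O=CC[C@H](O[Si](CC)(CC)CC)/C(C)=C/C(OC(=O)/C(C)=C\C)C(=O)OCc1ccc(OC)cc1 | intermediate
20 | 4-methoxybenzyl (3E,5S,7S,8Z)-8-(tert-butyldimethylsilyloxymethyl)-7-hydroxy-4-methyl-2-[(2Z)-2-methylbut-2-enoyloxy]-9-[(2R)-4-(methylsulfonylmethyl)-5-oxo-2,5-dihydrofuran-2-yl]-5-(triethylsilyloxy)nona-3,8-dienoate (C2 epimers) | CS(=O)(=O)CC1=C[C@@H](/C=C(/CO[Si](C)(C)C(C)(C)C)[C@@H](O)C[C@H](O[Si](CC)(CC)CC)/C(C)=C/C(OC(=O)/C(C)=C\C)C(=O)OCc2ccc(OC)cc2)OC1=O | intermediate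
21 | 4-methoxybenzyl (3E,5S,7S,8Z)-7-acetoxy-8-(tert-butyldimethylsilyloxymethyl)-4-methyl-2-[(2Z)-2-methylbut-2-enoyloxy]-9-[(2R)-4-(methylsulfonylmethyl)-5-oxo-2,5-dihydrofuran-2-yl]-5-(triethylsilyloxy)nona-3,8-dienoate (C2 epimers) | CS(=O)(=O)CC1=C[C@@H](/C=C(/CO[Si](C)(C)C(C)(C)C)[C@@H](OC(C)=O)C[C@H](O[Si](CC)(CC)CC)/C(C)=C/C(OC(=O)/C(C)=C\C)C(=O)OCc2ccc(OC)cc2)OC1=O | intermediate
22 | (3E,5S,7S,8Z)-7-acetoxy-5-hydroxy-8-(hydroxymethyl)-4-methyl-2-[(2Z)-2-methylbut-2-enoyloxy]-9-[(2R)-4-(methylsulfonylmethyl)-5-oxo-2,5-dihydrofuran-2-yl]nona-3,8-dienoic acid (C2 epimers) | CS(=O)(=O)CC1=C[C@@H](/C=C(/CO)[C@@H](OC(C)=O)C[C@H](O)/C(C)=C/C(OC(=O)/C(C)=C\C)C(=O)O)OC1=O | intermediate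
23 | C8 α-angeloyloxy allyl radical formed from 22 by loss of CO2 | CS(=O)(=O)CC1=C[C@@H](/C=C(/CO)[C@@H](OC(C)=O)C[C@H](O)/C(C)=C/[CH]OC(=O)/C(C)=C\C)OC1=O | intermediate
24 | C11 α-lactonyl radical with the ten-membered ring closed and the CH2SO2CH3 group still on C11 | CS(=O)(=O)C[C]1C(=O)O[C@@H]2/C=C(/CO)[C@@H](OC(C)=O)C[C@H](O)/C(C)=C/[C@@H](OC(=O)/C(C)=C\C)[C@@H]12 | intermediate
25 | (1S,3S,6R,7R,8R,4Z,9E)-3-acetoxy-8-angeloyloxy-1,15-dihydroxygermacra-4,9,11(13)-trien-12,6-olide (CNP0153210.6) | C=C1C(=O)O[C@@H]2/C=C(/CO)[C@@H](OC(C)=O)C[C@H](O)/C(C)=C/[C@@H](OC(=O)/C(C)=C\C)[C@@H]12 | target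

## Step count and risks

Total steps: 13. Longest linear sequence: 8 (steps 1, 2, 4, 5, 10, 11, 12, 13; the north branch 6, 7, 8, 9, 10, 11, 12, 13 is equally long).

**Most likely to fail, first: step 13.** The stabilized allyl radical may close slowly, so hydrodecarboxylation can compete. It may also attack through its tertiary C10 terminus to give an eight-membered ring, lose the 9E geometry by rotation, or give the C8 epimer. In addition, sulfinate can add back to the exo-methylene. The fallback separates the radical bond formation from the ring closure; it sets out from 17 and 10 and comes back to the route at 25. Brief TFA treatment of 17 gives (3E)-4-methyl-2-[(2Z)-2-methylbut-2-enoyloxy]-5-oxopent-3-enoic acid F1. The same 4CzIPN/K2HPO4 decarboxylative allylation, now intermolecular with butenolide 10, gives the α-methylene lactone enal F2 (radical addition anti to the C6 side chain; C8 epimers separated). Imidodiphosphorimidate-catalysed aldol reaction with 18 gives the β-silyloxy aldehyde F3. An intramolecular Nozaki–Hiyama–Kishi reaction (CrCl2, catalytic NiCl2, high dilution) then closes the ten-membered ring at C3–C4 to the macrocyclic alcohol F4. Acetylation gives the macrocyclic acetate F5, and HF·pyridine removes both silyl groups to give 25.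

**Second: step 10.** Face selectivity at C3 may be poor on this hindered, polyfunctional pair. The fallback sets the centre by reagent-controlled ketone reduction instead of carbonyl addition; it sets out from 10 and 19 and comes back at 20. Ligand-free CrCl2/NiCl2 coupling gives the C3-epimeric alcohols F6. Dess–Martin oxidation gives the C3 enone F7. Reduction with the methyl oxazaborolidine (CBS) catalyst and catecholborane, the catalyst enantiomer chosen for the 3S alcohol, returns 20.

**Third: step 9.** The α-branched enal carries several Lewis-basic esters and may react slowly or unselectively under silylium catalysis. The fallback uses a thioester aldol and a redox adjustment; it sets out from 17 and comes back at 19. A Ti(OiPr)4/chiral binaphthol Schiff-base catalysed Mukaiyama aldol reaction of 17 with trimethyl[1-(ethylsulfanyl)ethenyloxy]silane gives, after desilylation, the β-hydroxy S-ethyl thioester F8. TESOTf and 2,6-lutidine give the silyl ether F9. Fukuyama reduction (Et3SiH, 10% palladium on carbon, acetone) converts the thioester into the aldehyde 19.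

## Further compounds

F1 | step 13 | (3E)-4-methyl-2-[(2Z)-2-methylbut-2-enoyloxy]-5-oxopent-3-enoic acid (C2 epimers) | O=C/C(C)=C/C(OC(=O)/C(C)=C\C)C(=O)O
F2 | step 13 | α-methylene lactone enal with the C7–C8 bond made (C6/C7 trans, 8R, vinyl iodide and TBS ether retained) | C=C1C(=O)O[C@H](/C=C(/CO[Si](C)(C)C(C)(C)C)I)[C@H]1[C@H](OC(=O)/C(C)=C\C)/C=C(\C)C=O
F3 | step 13 | β-triethylsilyloxy aldehyde from aldol homologation of F2 (1S) | C=C1C(=O)O[C@H](/C=C(/CO[Si](C)(C)C(C)(C)C)I)[C@H]1[C@H](OC(=O)/C(C)=C\C)/C=C(\C)[C@@H](O[Si](CC)(CC)CC)CC=O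
F4 | step 13 | macrocyclic C3 alcohol (1-O-TES, 15-O-TBS derivative of 3-deacetyl 25) | C=C1C(=O)O[C@@H]2/C=C(/CO[Si](C)(C)C(C)(C)C)[C@@H](O)C[C@H](O[Si](CC)(CC)CC)/C(C)=C/[C@@H](OC(=O)/C(C)=C\C)[C@@H]12
F5 | step 13 | macrocyclic C3 acetate (1-O-TES, 15-O-TBS derivative of 25) | C=C1C(=O)O[C@@H]2/C=C(/CO[Si](C)(C)C(C)(C)C)[C@@H](OC(C)=O)C[C@H](O[Si](CC)(CC)CC)/C(C)=C/[C@@H](OC(=O)/C(C)=C\C)[C@@H]12
F6 | step 10 | C3-epimeric mixture of alcohol 20 | CS(=O)(=O)CC1=C[C@@H](/C=C(/CO[Si](C)(C)C(C)(C)C)C(O)C[C@H](O[Si](CC)(CC)CC)/C(C)=C/C(OC(=O)/C(C)=C\C)C(=O)OCc2ccc(OC)cc2)OC1=O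
F7 | step 10 | C3 enone corresponding to 20 | CS(=O)(=O)CC1=C[C@@H](/C=C(/CO[Si](C)(C)C(C)(C)C)C(=O)C[C@H](O[Si](CC)(CC)CC)/C(C)=C/C(OC(=O)/C(C)=C\C)C(=O)OCc2ccc(OC)cc2)OC1=O
F8 | step 9 | 4-methoxybenzyl (3E,5S)-7-(ethylsulfanyl)-5-hydroxy-4-methyl-2-[(2Z)-2-methylbut-2-enoyloxy]-7-oxohept-3-enoate (C2 epimers) | CCSC(=O)C[C@H](O)/C(C)=C/C(OC(=O)/C(C)=C\C)C(=O)OCc1ccc(OC)cc1
F9 | step 9 | 4-methoxybenzyl (3E,5S)-7-(ethylsulfanyl)-4-methyl-2-[(2Z)-2-methylbut-2-enoyloxy]-7-oxo-5-(triethylsilyloxy)hept-3-enoate (C2 epimers) | CCSC(=O)C[C@H](O[Si](CC)(CC)CC)/C(C)=C/C(OC(=O)/C(C)=C\C)C(=O)OCc1ccc(OC)cc1
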